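At their last readings the cedar run holds more target than side product, 49.1% against 45.6%, and the larch run less, 20.0% against 68.2%, on the same charge of starting material.

| setting | larch | cedar | spring | noon |
|---|---|---|---|---|
| starting material | 0.49 M | 0.49 M | 0.49 M | 0.49 M |
| coupling partner | 0.28 equiv | 0.83 equiv | 0.500 equiv | 1.20 equiv |
| remark | run made earlier | run made earlier |  |  |
| time |  |  | 30 min | 30 min |

| run | time / min | target / % | starting material / % | side product / % |
|---|---|---|---|---|
| larch | 2.50 | 11.1 | 46.4 | 42.9 |
| larch | 5.00 | 14.9 | 30.0 | 55.5 |
| larch | 8.00 | 17.8 | 20.1 | 62.6 |
| larch | 10.0 | 18.1 | 17.0 | 64.8 |
| larch | 12.0 | 19.2 | 14.4 | 66.5 |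
| larch | 15.0 | 20.0 | 11.3 | 68.2 |
| cedar | 1.00 | 17.1 | 60.7 | 22.8 |
| cedar | 3.00 | 31.8 | 31.3 | 37.3 |
| cedar | 5.00 | 38.3 | 19.9 | 41.8 |
| cedar | 8.00 | 43.9 | 11.4 | 44.4 |
| cedar | 12.0 | 47.7 | 5.7 | 45.2 |
| cedar | 15.0 | 49.1 | 5.1 | 45.6 |

(standard deviation of a reading: 0.3 percentage points)

- percent here means starting material units held: one side product counts as two

1. which of these there is most of at the end, counted by the starting material in it, spring (side product / target / starting material)
2. which of these there is most of at the end, counted by the starting material in it, noon (side product / target / starting material)
3. the largest of these amounts at the end, in percent of the starting material charged, spring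
4. the largest of these amounts at the end, in percent of the starting material charged, noon

I see two competing rates: target formation, going with starting material times free coupling partner, and side-product formation, going with starting material squared. Their ratio is therefore a constant times free partner over free starting material. From the first cedar reading, gain of target over gain of side product, times mean starting material over mean free partner, I read 0.809: this is the selectivity factor.

At the charge the ratio is the factor times the equivalents: 0.405 in spring and 0.971 at noon, both under one. But it rises as starting material falls, so I join the two ends by integrating. With n, the factor over its distance from one, at 4.25, and e the equivalents, the share of partner left when starting material reaches zero is the n-th power of ne over one plus ne. That gives 19.4% in spring, so target 40.3% and side product 59.7%. At noon it gives 46.7%, so target 63.9% and side product 36.1%. These are limits at zero starting material, which I take as my estimate for 30 min.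

The forecast says side product at 60% in spring and target at 62% at noon, with ranges 57.5% to 62.5% and 59% to 65%. It holds that “the side product looks second order in starting material” and uses a factor of 0.75, where I have 0.809, and my noon target stands higher.

Spring ends at 59.5% of side product, noon at 62.3% of target.

    starting material + coupling partner → target (k = 0.0100 M⁻¹ s⁻¹)
    2 starting material → side product (k = 0.00630 M⁻¹ s⁻¹)
    target → over-reaction product (k = 1.10 × 10⁻⁵ s⁻¹)

At noon 47.2% of the charged partner is free at the end, and the factor 0.809 gave 46.7%. For the neighbour of noon with 0.720 equiv of partner, the factor gives, at zero starting material, 30.1% of partner left and target 50.4% against side product 49.6%. After 30.0 min that flask holds 47.7% target, 49.9% side product and 33% free partner.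

The earlier runs and the new flask were computed with made-up constants; the scatter is artificial.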